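**Retrosynthetic overview**
- Cut both C11=C12 and C11'=C12' olefins (Horner–Wadsworth–Emmons): symmetric C10 trienedial + C15 phosphonate + (S)-epoxy-C15 phosphonate. The dialdehyde's symmetry is broken in one flask by two consecutive, different olefinations.
- The C10 dialdehyde comes from furan: oxidative ring-opening (dearomatisation) to malealdehyde, double Wittig with Ph3P=C(CH3)CHO in the same flask, then Z→E isomerisation.
- Both C15 phosphonates come from (3E,5E)-pseudoionone by vinylmagnesium bromide addition, O-phosphitylation and [2,3] phosphite→phosphonate shift.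
- The only stereocentre is set by Shi epoxidation of the isolated olefin of pseudoionone, before chain extension.
- Rings: the oxirane is the only ring made (step 3); the furan ring is opened and no other ring is formed.

Assumption: (3E,5E)-pseudoionone is bought as the single geometric isomer; the cheaper E/Z mixture would first need enrichment by fractional distillation.

**Step 1**
Reactants: 1 furan; 2 2-(triphenylphosphoranylidene)propanal
Product: 6 (2E,4E,6E)-2,7-dimethylocta-2,4,6-trienedial, via malealdehyde 3 (not isolated), via (2E,4Z)-2-methylhexa-2,4-dienedial 4 (not isolated), via (2E,4Z,6E)-2,7-dimethylocta-2,4,6-trienedial 5 (not isolated)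
Conditions: DMDO (1.0 equiv, 0.08 M in acetone), 1 (1.2 equiv), −20 → 20 °C, 1 h; then 2 (2.1 equiv), CH2Cl2, 20 °C, 16 h; then I2 (2 mol%), daylight, 20 °C, 2 h; crystallise
Reagents that add atoms: dimethyldioxirane (DMDO), CC1(C)OO1
Why: Electrophilic oxygen transfer from DMDO to furan gives the 2,3-epoxide, which opens to the cis-enedial 3 (oxidative dearomatisation of furan), the formyl-stabilised ylide 2 then olefinates both unhindered aldehydes E-selectively (Wittig reaction) but not the deactivated α-methyl enals it creates, and iodine-catalysed isomerisation turns the central Z olefin into the more stable, crystalline all-E dialdehyde.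

**Step 2**
Reactants: 7 (3E,5E)-pseudoionone
Product: 10 diethyl [(2E,4E,6E)-3,7,11-trimethyldodeca-2,4,6,10-tetraen-1-yl]phosphonate, via bromomagnesium alkoxide 8 (not isolated), via allyl phosphite 9 (not isolated)
Conditions: vinylmagnesium bromide (1.1 equiv), THF, −20 → 0 °C; then ClP(OEt)2 (1.15 equiv), 0 → 25 °C, 12 h
Reagents that add atoms: vinylmagnesium bromide, C=C[Mg]Br; diethyl chlorophosphite, CCOP(Cl)OCC
Why: 1,2-Addition of vinylmagnesium bromide to the dienone, O-phosphitylation of the tertiary alkoxide and [2,3]-sigmatropic allyl phosphite→allylphosphonate rearrangement (driven by P=O formation and triene conjugation) give the primary phosphonate, mainly 2E because the dienyl chain sits pseudo-equatorial in the envelope transition state, and any 2Z isomer converges in step 5.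

**Step 3**
Reactants: 7 (3E,5E)-pseudoionone
Product: 11 (3E,5E)-8-[(2S)-3,3-dimethyloxiran-2-yl]-6-methylocta-3,5-dien-2-one
Conditions: ent-Shi ketone (1,2:4,5-di-O-isopropylidene-β-L-erythro-2,3-hexodiulo-2,6-pyranose, 30 mol%), Oxone (2KHSO5·KHSO4·K2SO4, 1.4 equiv KHSO5), K2CO3, Bu4NHSO4 (4 mol%), MeCN/CH2(OMe)2/aq. Na2B4O7–Na2EDTA buffer, pH 10.5, 0 °C, 2 h
Reagents that add atoms: Oxone (potassium peroxymonosulfate), [K+].[O-]S(=O)(=O)OO
Why: Shi asymmetric epoxidation, in which the chiral dioxirane attacks only the isolated electron-rich trisubstituted olefin (the dienone olefins are deactivated) through the spiro transition state, and the L-fructose-derived ketone delivers oxygen to the face that gives the (S)-epoxide (the D-fructose-derived ketone gives R), typically about 90% ee for this olefin class.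

**Step 4**
Reactants: 11 (3E,5E)-8-[(2S)-3,3-dimethyloxiran-2-yl]-6-methylocta-3,5-dien-2-one
Product: 14 diethyl [(2E,4E,6E)-9-[(2S)-3,3-dimethyloxiran-2-yl]-3,7-dimethylnona-2,4,6-trien-1-yl]phosphonate, via bromomagnesium alkoxide 12 (not isolated), via allyl phosphite 13 (not isolated)
Conditions: vinylmagnesium bromide (1.05 equiv), THF, −78 → −30 °C; then ClP(OEt)2 (1.1 equiv), −30 → 20 °C, 12 h; aq. NaHCO3 work-up
Reagents that add atoms: vinylmagnesium bromide, C=C[Mg]Br; diethyl chlorophosphite, CCOP(Cl)OCC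
Why: The same carbonyl addition, O-phosphitylation and [2,3]-sigmatropic phosphite→phosphonate rearrangement as in step 2, with ketone addition at low temperature far faster than any attack on the trisubstituted epoxide, so the (S)-centre, which takes no part in bond changes, is carried through unchanged.

**Step 5**
Reactants: 6 (2E,4E,6E)-2,7-dimethylocta-2,4,6-trienedial; 10 diethyl [(2E,4E,6E)-3,7,11-trimethyldodeca-2,4,6,10-tetraen-1-yl]phosphonate; 14 diethyl [(2E,4E,6E)-9-[(2S)-3,3-dimethyloxiran-2-yl]-3,7-dimethylnona-2,4,6-trien-1-yl]phosphonate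
Product: 16 (2'S)-1',2'-epoxy-1',2'-dihydro-ψ,ψ-carotene, via C25 polyenal 15 (not isolated)
Conditions: 6 (1.0 equiv) + 10 (0.95 equiv), THF, −40 °C, KOtBu (0.95 equiv) added over 1 h, then −20 °C, 1 h; then 14 (1.1 equiv), KOtBu (1.15 equiv), −20 → 20 °C, 3 h; H2O work-up; heptane, reflux, N2, dark, 2 h; chromatography on neutral Al2O3, crystallise
Reagents that add atoms: none
Why: Two consecutive Horner–Wadsworth–Emmons olefinations break the symmetry of 6, because its two formyl groups activate each other through the triene whereas the remaining formyl group of 15 is a donor-conjugated, slower polyenal, each olefination gives an E-disubstituted olefin, the base-stable epoxide centre is untouched, and heating equilibrates residual 9Z/9'Z isomers to the all-E polyene, which crystallises.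

**Compound list**
1 | furan | c1ccoc1 | starting material
2 | 2-(triphenylphosphoranylidene)propanal | CC(C=O)=P(c1ccccc1)(c1ccccc1)c1ccccc1 | starting material
3 | malealdehyde, (Z)-but-2-enedial | O=C/C=C\C=O | intermediate
4 | (2E,4Z)-2-methylhexa-2,4-dienedial | O=C/C(C)=C/C=C\C=O | intermediate
5 | (2E,4Z,6E)-2,7-dimethylocta-2,4,6-trienedial | O=C/C(C)=C/C=C\C=C(/C)C=O | intermediate
6 | (2E,4E,6E)-2,7-dimethylocta-2,4,6-trienedial | O=C/C(C)=C/C=C/C=C(\C)C=O | intermediate
7 | (3E,5E)-pseudoionone, (3E,5E)-6,10-dimethylundeca-3,5,9-trien-2-one | CC(=O)/C=C/C=C(\C)CCC=C(C)C | starting material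
8 | bromomagnesium (4E,6E)-3,7,11-trimethyldodeca-1,4,6,10-tetraen-3-olate (racemic) | C=CC(C)(O[Mg]Br)/C=C/C=C(\C)CCC=C(C)C | intermediate
9 | diethyl (4E,6E)-3,7,11-trimethyldodeca-1,4,6,10-tetraen-3-yl phosphite (racemic) | C=CC(C)(OP(OCC)OCC)/C=C/C=C(\C)CCC=C(C)C | intermediate
10 | diethyl [(2E,4E,6E)-3,7,11-trimethyldodeca-2,4,6,10-tetraen-1-yl]phosphonate | CCOP(=O)(OCC)C/C=C(C)/C=C/C=C(\C)CCC=C(C)C | intermediate
11 | (3E,5E)-8-[(2S)-3,3-dimethyloxiran-2-yl]-6-methylocta-3,5-dien-2-one | CC(=O)/C=C/C=C(\C)CC[C@@H]1OC1(C)C | intermediate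
12 | bromomagnesium (4E,6E)-9-[(2S)-3,3-dimethyloxiran-2-yl]-3,7-dimethylnona-1,4,6-trien-3-olate (both C3 epimers) | C=CC(C)(O[Mg]Br)/C=C/C=C(\C)CC[C@@H]1OC1(C)C | intermediate
13 | diethyl (4E,6E)-9-[(2S)-3,3-dimethyloxiran-2-yl]-3,7-dimethylnona-1,4,6-trien-3-yl phosphite (both C3 epimers) | C=CC(C)(OP(OCC)OCC)/C=C/C=C(\C)CC[C@@H]1OC1(C)C | intermediate
14 | diethyl [(2E,4E,6E)-9-[(2S)-3,3-dimethyloxiran-2-yl]-3,7-dimethylnona-2,4,6-trien-1-yl]phosphonate | CCOP(=O)(OCC)C/C=C(C)/C=C/C=C(\C)CC[C@@H]1OC1(C)C | intermediate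
15 | (2E,4E,6E,8E,10E,12E,14E)-2,7,11,15,19-pentamethylicosa-2,4,6,8,10,12,14,18-octaenal (C25 polyenal) | CC(C)=CCC/C(C)=C/C=C/C(C)=C/C=C/C(C)=C/C=C/C=C(\C)C=O | intermediate
16 | (2'S)-1',2'-epoxy-1',2'-dihydro-ψ,ψ-carotene, (S)-lycopene 1,2-epoxide, all-E | CC(C)=CCC/C(C)=C/C=C/C(C)=C/C=C/C(C)=C/C=C/C=C(C)/C=C/C=C(C)/C=C/C=C(\C)CC[C@@H]1OC1(C)C | target

**Step count**
Total: 5 steps. Longest linear sequence: 3 steps (7 → 11 → 14 → 16).

**Steps most likely to fail and fallbacks**

Step 5 (one-flask double olefination). Mono-selectivity is kinetic, not absolute, so lycopene and the bis-epoxide form as by-products and must be separated, and some chiral phosphonate is lost. The fallback sets out from 6 and comes back at 15. Partial mono-acetalisation of 6 (MeOH, cat. pyridinium p-toluenesulfonate, 0 °C, unreacted 6 recycled) gives (2E,4E,6E)-8,8-dimethoxy-2,7-dimethylocta-2,4,6-trienal F8. Olefination of F8 with 10 (KOtBu, THF) gives (2E,4E,6E,8E,10E,12E,14E)-1,1-dimethoxy-2,7,11,15,19-pentamethylicosa-2,4,6,8,10,12,14,18-octaene F9. Aqueous oxalic acid in acetone releases 15, which is isolated pure and then combined 1:1 with 14 as in the second stage of step 5.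

Step 1 (one-flask furan opening and double formyl-olefination). Malealdehyde may oligomerise, or the product enals may be over-homologated by 2. The fallback sets out from 1 and comes back at 6. Br2, MeOH, Na2CO3 at −40 °C gives 2,5-dimethoxy-2,5-dihydrofuran F1. Acidic methanolysis (MeOH, HC(OMe)3, cat. H2SO4) opens F1 to (E)-1,1,4,4-tetramethoxybut-2-ene F2. Double BF3·OEt2-catalysed enol-ether condensation of F2 with 1-methoxyprop-1-ene gives (E)-1,1,3,6,8,8-hexamethoxy-2,7-dimethyloct-4-ene F3. Hot aqueous acetic acid hydrolyses the acetals and eliminates methanol to give 6.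

Step 4 (epoxide in the presence of magnesium halide and a chlorophosphite). Lewis-acid opening or rearrangement of the oxirane could erode yield. The fallback sets out from 11 and comes back at 14, avoiding organomagnesium and chlorophosphite reagents. Olefination of 11 with triethyl phosphonoacetate (NaH, THF) gives ethyl (2E,4E,6E)-9-[(2S)-3,3-dimethyloxiran-2-yl]-3,7-dimethylnona-2,4,6-trienoate F4. Reduction with i-Bu2AlH (toluene, −78 °C) gives (2E,4E,6E)-9-[(2S)-3,3-dimethyloxiran-2-yl]-3,7-dimethylnona-2,4,6-trien-1-ol F5. MsCl and Et3N form (2E,4E,6E)-9-[(2S)-3,3-dimethyloxiran-2-yl]-3,7-dimethylnona-2,4,6-trien-1-yl methanesulfonate F6, which LiBr in THF at 0 °C converts to (3S)-3-[(3E,5E,7E)-9-bromo-3,7-dimethylnona-3,5,7-trien-1-yl]-2,2-dimethyloxirane F7. Michaelis–Becker substitution of F7 with NaP(O)(OEt)2 in THF gives 14.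

**Further compounds**
F1 | step 1 | 2,5-dimethoxy-2,5-dihydrofuran (cis/trans mixture) | COC1C=CC(OC)O1
F2 | step 1 | (E)-1,1,4,4-tetramethoxybut-2-ene | COC(OC)/C=C/C(OC)OC
F3 | step 1 | (E)-1,1,3,6,8,8-hexamethoxy-2,7-dimethyloct-4-ene (diastereomer mixture) | COC(OC)C(C)C(OC)/C=C/C(OC)C(C)C(OC)OC
F4 | step 4 | ethyl (2E,4E,6E)-9-[(2S)-3,3-dimethyloxiran-2-yl]-3,7-dimethylnona-2,4,6-trienoate | CCOC(=O)/C=C(C)/C=C/C=C(\C)CC[C@@H]1OC1(C)C
F5 | step 4 | (2E,4E,6E)-9-[(2S)-3,3-dimethyloxiran-2-yl]-3,7-dimethylnona-2,4,6-trien-1-ol | OC/C=C(C)/C=C/C=C(\C)CC[C@@H]1OC1(C)C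
F6 | step 4 | (2E,4E,6E)-9-[(2S)-3,3-dimethyloxiran-2-yl]-3,7-dimethylnona-2,4,6-trien-1-yl methanesulfonate | CS(=O)(=O)OC/C=C(C)/C=C/C=C(\C)CC[C@@H]1OC1(C)C
F7 | step 4 | (3S)-3-[(3E,5E,7E)-9-bromo-3,7-dimethylnona-3,5,7-trien-1-yl]-2,2-dimethyloxirane | BrC/C=C(C)/C=C/C=C(\C)CC[C@@H]1OC1(C)C
F8 | step 5 | (2E,4E,6E)-8,8-dimethoxy-2,7-dimethylocta-2,4,6-trienal | O=C/C(C)=C/C=C/C=C(\C)C(OC)OC
F9 | step 5 | (2E,4E,6E,8E,10E,12E,14E)-1,1-dimethoxy-2,7,11,15,19-pentamethylicosa-2,4,6,8,10,12,14,18-octaene | CC(C)=CCC/C(C)=C/C=C/C(C)=C/C=C/C(C)=C/C=C/C=C(\C)C(OC)OC
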